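Conventions and one assumption. Ring A is the benzoate ring (C1 carries the ester carbon, C2 a prenyl ether, C6 the bridging oxygen). Ring B carries the bridging oxygen on C1', a prenyl ether on C2', H on C3', methoxy on C4', C-prenyl on C5' and hydroxymethyl on C6'. Prenyl = 3-methylbut-2-en-1-yl, MOM = methoxymethyl, TBS = tert-butyldimethylsilyl, TMS = trimethylsilyl. Benzaldehydes 1–6 are numbered from the formyl carbon, so aldehyde C2, C3, C5 and C6 become C1', C2', C4' and C5'. The target has no stereocentre and no stereogenic double bond. The precursors and the product of the key step, as drawn in the compound list, map atom for atom onto the target. Assumption: tributyl(3-methylbut-2-en-1-yl)stannane, chloromethyl methyl ether, isopropyl isocyanate and PhNTf2 are purchasable reagents.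

## Structural features

The target is an open diaryl ether: two benzene rings joined only through one oxygen, with no further ring. Ring A is a methyl benzoate whose carboxyl carbon on C1 lies between a prenyl ether on C2 and the bridging oxygen on C6. Ring B is pentasubstituted, with four different substituents besides the bridging oxygen and a single ring hydrogen on C3'. No stereocentre exists, so every difficulty is one of regiochemistry and chemoselectivity. The fragile parts are the two aryl prenyl ethers (cleaved by acid, rearranged by heat), the three trisubstituted alkenes (attacked by bromine and strong acid), the benzylic alcohol on an electron-rich ring, and an ester that this alcohol could reach to form an eight-membered lactone. The real difficulty is the C6–O–C1' ether, which has three ortho substituents around it, together with the contiguous oxygen–carboxyl–oxygen pattern of ring A. That pattern, a carboxyl carbon on C1 between oxygens on C2 and C6, is what the key step uses: it is the imprint of a 3-oxygenated benzyne that accepted an oxygen nucleophile at its remote carbon and CO2 at the carbon next to the alkoxy group.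

## Logic of the disconnections

27 to 26: the O–Si bond of a silyl ether is restored on the hydroxymethyl oxygen. The primary alcohol stays masked to the end so that it is neither alkylated nor able to attack the neighbouring ester. The forward step must free it without a base strong enough to drive transesterification.

26 to 24 and 25: both aryl O–CH2 bonds of the prenyl ethers are cut, so two molecules of 25 are needed for each molecule of 24. Aryl prenyl ethers would not survive arene bromination, organolithium chemistry or acid, and an allylic ether beside an aryne invites an intramolecular ene reaction. Cutting here lets both ethers be made in one basic operation, which must alkylate oxygen, including the hydrogen-bonded salicylate hydroxyl.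

24 to 22: the two phenols are traced back to two aryl acetals (ArO–CH2OCH3 bonds). These groups do more than protect: one directs the lithiation leading to 17 and polarizes the aryne, the other distinguishes the two catechol oxygens of ring B. The forward step must remove both without Brønsted acid, because the C-prenyl alkene and the benzylic ether are present.

22 to 21: the ester O–CH3 bond is cut. Alkylating the carboxylate oxygen avoids acyl substitution at a carbonyl flanked by two ortho substituents.

21 to 9, 17 and 18: the C6–O bond and the C1–carboxyl bond are cut together. This divides the molecule into a complete ring B phenol, a three-substituent aryne precursor and a one-carbon unit, and it replaces a hindered aryl halide substitution by addition to a small, very electrophilic acceptor. The forward step must add the phenoxide regioselectively and must carboxylate the aryl anion faster than it is protonated.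

9 to 7: the benzylic O–Si bond is cut. The forward step must tell a phenol from a primary alcohol; this is done by silylating both (8) and using the much greater base lability of the aryl silyl ether.

7 to 6: the hydroxymethyl carbon is traced to a formyl group. The aldehyde is kept until here because it differentiates the two phenols, steers both brominations and activates the ortho bromide toward palladium.

6 to 5: the bond between C5' and the prenyl CH2 is cut, giving an aryl bromide and a prenyl-metal partner. The forward coupling must transfer the prenyl group without allylic transposition.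

5 to 4: the C–Br bond is cut. The forward bromination must choose the position para to the acetal oxygen over the position between the two alkoxy groups, and it must come before any alkene is present.

4 to 3: the C4'–OCH3 bond is cut to an aryl bromide and methoxide. This turns the easiest electrophilic substitution of the ring into an oxygen substituent; the forward step is a copper-mediated substitution on a phenoxide-bearing ring.

3 to 2: the O–CH2OCH3 bond on the C2' oxygen is cut. The forward step must alkylate only one of two adjacent phenols, which the chelated, conjugated C1' phenoxide makes possible.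

2 to 1: the C–Br bond is cut; the forward bromination is directed para to the chelated hydroxyl and meta to the formyl group.

17 to 15: the O–SO2CF3 bond is cut and the carbamate restored (through 16). The carbamate is needed as the directing group and must leave under conditions that keep the aryl–silicon bond.

15 to 12: the aryl C–Si bond is cut (through 13 and 14). The forward lithiation must occur at the carbon between the two oxygen substituents, which both direct there.

12 to 11: the carbamate O–C(=O) bond is cut; a simple addition of the phenol to an isocyanate remakes it.

11 to 10: one O–CH2OCH3 bond is cut, leading to a symmetrical diphenol. The forward step is a statistical mono-protection.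

## Other disconnections considered

Alternative 1: The cut goes through ring B (C1'–C6', C3'–C4', C4'–C5'), so that ring B and an eight-membered lactone A1 arise together from the tethered zerovalent chromium carbene A2. In A2 the carbene oxygen is the ring A aryloxy oxygen, the carbene carbon carries a 1-tert-butoxyvinyl group, and the ring A carboxyl is esterified with a prenyl-substituted propargyl alcohol. The forward key step is a Dötz benzannulation in dilute solution: CO loss, alkyne insertion, CO insertion and electrocyclization to A1.
- In its favour: the substitution pattern of ring B is written into the chain, so no electrophilic substitution has to be steered. Three C–C bonds and two rings form in one step, and methanolysis of the lactone would deliver the ester and the benzylic alcohol together. On bonds formed per step it is better than the chosen plan.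
- Against it: aryloxycarbene complexes are far harder to make and keep than alkoxy ones. The tether must hold an eight-membered ring during insertion, and cyclobutenone, indene and furan side paths are typical of this chemistry. Stoichiometric chromium is also needed.
- Comparison: after A1 there remain methylation of the C4' phenol, acid cleavage of the tert-butyl ether beside a prenyl group, opening of a hindered lactone, acetal removal and two prenylations. The step count would therefore not fall below that of the chosen plan, and the mechanism is less predictable. Neither plan has to control a stereocentre, so they are equal there.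

Alternative 2: Only C1'–C6' is cut. The acyclic precursor A4 carries the ring A aryloxy group on an sp3 carbon next to a ketone, a methyl enol ether as a masked carbonyl, a prenyl-bearing methine and a keto acetal. Cs2CO3 should form the enolate at C1', add it to the C6' ketone and, after dehydration and enolization, give the phenol A3.
- In its favour: the hindered diaryl ether bond is made as a simple alkyl aryl ether before ring B exists, ring A carries its prenyl ether and ester from the start, and no metal is needed. On these points it is better than the chosen plan.
- Against it: A4 is a sensitive polycarbonyl chain with three acidic sites, of which the doubly activated prenyl methine is the most acidic, so other aldol modes and enol ether isomerization compete. The enol ether must place C2' and C5' cis for closure.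
- Comparison: after A3, unmasking the acetal needs acid in the presence of an aryl prenyl ether and a C-prenyl group, followed by reduction and prenylation. That endgame is about as long as the chosen one, but the synthesis of A4 would be longer and less secure than the two aromatic fragments. The regiochemistry is equally well defined in both plans.

Alternative 3: C1–C2 and C5–C6 of ring A are cut. The aryloxypropiolate A6, carrying complete ring B, would react with the ketene acetal diene A7 in a Diels–Alder reaction; loss of methanol and hydrolysis of the aryl trimethylsilyl ether would give the salicylate A5.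
- In its favour: ring A arrives with the ester and a free hydroxyl, so it needs no protecting group, and the endgame shrinks to prenylation and desilylation, shorter than in the chosen plan. The regiochemistry follows from the polarization of both partners, and no anion has to be trapped in competition with protonation.
- Against it: A6 requires an alkynyl aryl ether to be made from a di-ortho-substituted phenol, a multistep sequence using organolithium reagents. The oxygen donor makes the alkyne a poor dienophile, and the heat then needed threatens the aryl prenyl ether through Claisen rearrangement. Ring B must also already carry its prenyl ether, which costs a protecting-group exchange because arene bromination has to precede any alkene.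
- Comparison: the total length would be similar, with more risk placed in the preparation of A6. In ring B chemistry and in the absence of stereochemical issues the two plans are equal.

Key step: step 12

## Route

Step 1
Reactants: 1 2,3-dihydroxybenzaldehyde
Product: 2 5-bromo-2,3-dihydroxybenzaldehyde
Conditions: Br2, NaOAc, AcOH, 0 °C → rt
Reagents that add atoms: bromine, BrBr
Why: Electrophilic aromatic bromination; C5 is para to the chelated C2 hydroxyl and is the only free position neither ortho nor para to the deactivating formyl group, while NaOAc buffers the HBr.

Step 2
Reactants: 2 5-bromo-2,3-dihydroxybenzaldehyde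
Product: 3 5-bromo-2-hydroxy-3-(methoxymethoxy)benzaldehyde
Conditions: NaH (2.2 equiv), DMSO–THF, rt; MOMCl (1.0 equiv), rt
Reagents that add atoms: chloromethyl methyl ether, COCCl
Why: Williamson-type O-alkylation after double deprotonation; the C2 oxygen anion is conjugated with and chelated to the formyl group, so the limiting electrophile should be taken by the more nucleophilic C3 oxygen.

Step 3
Reactants: 3 5-bromo-2-hydroxy-3-(methoxymethoxy)benzaldehyde
Product: 4 2-hydroxy-5-methoxy-3-(methoxymethoxy)benzaldehyde
Conditions: NaOMe, CuBr (cat.), MeOH–DMF, 110 °C
Reagents that add atoms: sodium methoxide, C[O-].[Na+]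
Why: Copper-catalysed Ullmann-type methoxylation of an aryl bromide, the classical conversion of bromohydroxybenzaldehydes into methoxyhydroxybenzaldehydes; the acetal and the aldehyde tolerate hot methoxide.

Step 4
Reactants: 4 2-hydroxy-5-methoxy-3-(methoxymethoxy)benzaldehyde
Product: 5 6-bromo-2-hydroxy-5-methoxy-3-(methoxymethoxy)benzaldehyde
Conditions: NBS, MeCN, 0 °C → rt
Reagents that add atoms: N-bromosuccinimide, O=C1CCC(=O)N1Br
Why: Electrophilic aromatic bromination; C6 is para to the acetal oxygen and ortho to the methoxy group, whereas C4 lies between two alkoxy groups, and 3,5-dialkoxybenzaldehydes are known to brominate ortho to the formyl group. The neutral conditions spare the acetal, and no alkene is present yet.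

Step 5
Reactants: 5 6-bromo-2-hydroxy-5-methoxy-3-(methoxymethoxy)benzaldehyde
Product: 6 2-hydroxy-5-methoxy-3-(methoxymethoxy)-6-(3-methylbut-2-en-1-yl)benzaldehyde
Conditions: tributyl(prenyl)stannane, Pd(PPh3)4 (cat.), DMF, 90 °C
Reagents that add atoms: tributyl(3-methylbut-2-en-1-yl)stannane, CCCC[Sn](CCCC)(CCCC)CC=C(C)C
Why: Stille cross-coupling; the ortho formyl group assists oxidative addition to zerovalent palladium, prenyl transfer from tin under these conditions normally gives the linear prenyl arene, and the free phenol is tolerated.

Step 6
Reactants: 6 2-hydroxy-5-methoxy-3-(methoxymethoxy)-6-(3-methylbut-2-en-1-yl)benzaldehyde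
Product: 7 2-(hydroxymethyl)-4-methoxy-6-(methoxymethoxy)-3-(3-methylbut-2-en-1-yl)phenol
Conditions: NaBH4, THF–MeOH, 0 °C; aq. NH4Cl
Reagents that add atoms: none
Why: Hydride reduction of an aryl aldehyde; alkene, acetal and aryl ethers are inert, and the neutral quench avoids quinone methide formation from the 2-hydroxybenzyl alcohol.

Step 7
Reactants: 7 2-(hydroxymethyl)-4-methoxy-6-(methoxymethoxy)-3-(3-methylbut-2-en-1-yl)phenol
Product: 9 2-[(tert-butyldimethylsilyloxy)methyl]-4-methoxy-6-(methoxymethoxy)-3-(3-methylbut-2-en-1-yl)phenol, via bis-silyl ether 8 (not isolated)
Conditions: TBSCl (2.2 equiv), imidazole, DMF, rt; then K2CO3, MeOH, rt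
Reagents that add atoms: tert-butyldimethylsilyl chloride, CC(C)(C)[Si](C)(C)Cl
Why: Silylation of both hydroxyls followed by selective base methanolysis of the aryl silyl ether, which is far more labile than the alkyl silyl ether because phenoxide is the better leaving group; any silyl migration equilibrium also leaves silicon on the alkyl oxygen.

Step 8
Reactants: 10 resorcinol
Product: 11 3-(methoxymethoxy)phenol
Conditions: NaH (1 equiv), DMF, 0 °C; MOMCl (1 equiv), 0 °C → rt; resorcinol in excess
Reagents that add atoms: chloromethyl methyl ether, COCCl
Why: Statistical mono-O-alkylation of a symmetrical diphenol; the excess of resorcinol limits double protection and is washed out with water.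

Step 9
Reactants: 11 3-(methoxymethoxy)phenol
Product: 12 3-(methoxymethoxy)phenyl N-isopropylcarbamate
Conditions: i-PrNCO, Et3N (cat.), CH2Cl2, rt
Reagents that add atoms: isopropyl isocyanate, CC(C)N=C=O
Why: Base-catalysed addition of a phenol to an isocyanate; the N-monoalkyl carbamate is chosen because it directs lithiation and later leaves under mild E1cB conditions.

Step 10
Reactants: 12 3-(methoxymethoxy)phenyl N-isopropylcarbamate
Product: 15 3-(methoxymethoxy)-2-(trimethylsilyl)phenyl N-isopropylcarbamate, via N-silyl carbamate 13 (not isolated), via N-silyl C-silyl carbamate 14 (not isolated)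
Conditions: TBSOTf (1.05 equiv), TMEDA, Et2O, 0 °C → rt; n-BuLi, TMEDA, −78 °C; TMSCl, −78 °C → rt; aq. NH4Cl
Reagents that add atoms: chlorotrimethylsilane, C[Si](C)(C)Cl; tert-butyldimethylsilyl trifluoromethanesulfonate, CC(C)(C)[Si](C)(C)OS(=O)(=O)C(F)(F)F (its silyl group appears in intermediates 13 and 14 only)
Why: Directed ortho-metalation; transient N-silylation blocks N–H deprotonation (the silyl triflate is kept near one equivalent and amine-buffered so that the acetal is not touched), the carbamate and acetal oxygens then direct lithiation cooperatively to the carbon between them, and the N–Si bond is hydrolysed on work-up after the TMSCl quench.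

Step 11
Reactants: 15 3-(methoxymethoxy)-2-(trimethylsilyl)phenyl N-isopropylcarbamate
Product: 17 3-(methoxymethoxy)-2-(trimethylsilyl)phenyl trifluoromethanesulfonate, via silylphenol 16 (not isolated)
Conditions: DBU, Et2NH, MeCN, 40 °C; then PhNTf2, rt
Reagents that add atoms: N-phenylbis(trifluoromethanesulfonimide), O=S(=O)(N(c1ccccc1)S(=O)(=O)C(F)(F)F)C(F)(F)F
Why: E1cB cleavage of the N–H carbamate (the isocyanate is scavenged by Et2NH as a urea) releases the phenoxide of 16, which is sulfonylated in the same flask; a one-pot carbamate-to-triflate conversion that keeps the aryl–silicon bond.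

Step 12
Reactants: 9 2-[(tert-butyldimethylsilyloxy)methyl]-4-methoxy-6-(methoxymethoxy)-3-(3-methylbut-2-en-1-yl)phenol; 17 3-(methoxymethoxy)-2-(trimethylsilyl)phenyl trifluoromethanesulfonate; 18 carbon dioxide
Product: 21 2-(methoxymethoxy)-6-[2-[(tert-butyldimethylsilyloxy)methyl]-4-methoxy-6-(methoxymethoxy)-3-(3-methylbut-2-en-1-yl)phenoxy]benzoic acid, via potassium phenoxide 19 (not isolated), via 3-(methoxymethoxy)benzyne 20 (not isolated)
Conditions: KH, THF, 0 °C → rt; then CO2 (1 atm), KF, 18-crown-6, slow addition of 17, THF, 0 °C → rt; cold aq. citric acid
Reagents that add atoms: potassium hydride, [K+].[H-] (its potassium appears in intermediate 19 only)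
Why: Fluoride attacks the trimethylsilyl group of 17 and 1,2-elimination of triflate releases aryne 20 slowly and at low concentration. The methoxymethoxy group distorts the triple bond by inductive withdrawal, so the carbon remote from it (future C6) is the more linear and more electrophilic one, and phenoxide 19 adds there to form the C6–O bond. The aryl anion then sits on future C1, next to the acetal oxygen that stabilizes it inductively and holds the potassium ion, and it adds to CO2 to form the C1–carboxyl bond. The closest known reaction type is the three-component coupling of arynes, heteroatom nucleophiles and CO2 (as in anthranilate synthesis from amines), combined with the well-established O-arylation of phenoxides by arynes. No ring is closed and no stereocentre is formed. The step needs regioselectivity, which the alkoxy group of the aryne secures, and carboxylation faster than protonation, which is served by making 19 with KH (H2 as the only by-product), by a solvent without acidic hydrogen and by saturation with CO2. It also needs the phenoxide to outrun fluoride and the prenyl alkene as aryne traps; slow addition of 17 keeps the phenoxide in large excess over the aryne, and anion addition is much faster than an intermolecular ene reaction. A small, strongly electrophilic aryne should accept the di-ortho-substituted phenoxide far more readily than a hindered aryl halide would.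

Step 13
Reactants: 21 2-(methoxymethoxy)-6-[2-[(tert-butyldimethylsilyloxy)methyl]-4-methoxy-6-(methoxymethoxy)-3-(3-methylbut-2-en-1-yl)phenoxy]benzoic acid
Product: 22 methyl 2-(methoxymethoxy)-6-[2-[(tert-butyldimethylsilyloxy)methyl]-4-methoxy-6-(methoxymethoxy)-3-(3-methylbut-2-en-1-yl)phenoxy]benzoate
Conditions: MeI, K2CO3, DMF, rt
Reagents that add atoms: iodomethane, CI
Why: SN2 O-alkylation of the carboxylate; reaction at the carboxylate oxygen is insensitive to the two ortho substituents that would block Fischer esterification, and no acid touches the acetals.

Step 14
Reactants: 22 methyl 2-(methoxymethoxy)-6-[2-[(tert-butyldimethylsilyloxy)methyl]-4-methoxy-6-(methoxymethoxy)-3-(3-methylbut-2-en-1-yl)phenoxy]benzoate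
Product: 24 methyl 2-hydroxy-6-[2-[(tert-butyldimethylsilyloxy)methyl]-6-hydroxy-4-methoxy-3-(3-methylbut-2-en-1-yl)phenoxy]benzoate, via bis(trimethylsilyl) ether 23 (not isolated)
Conditions: TMSOTf, 2,2'-bipyridyl, MeCN, 0 °C → rt; then H2O, rt
Reagents that add atoms: trimethylsilyl trifluoromethanesulfonate, C[Si](C)(C)OS(=O)(=O)C(F)(F)F (its silyl groups appear in intermediate 23 only)
Why: Silyl triflate/2,2'-bipyridyl cleavage of aromatic methoxymethyl ethers; each ArO–CH2OMe becomes an aryl trimethylsilyl ether while bipyridyl captures the methoxymethyl cation, and water then hydrolyses the aryl silyl ethers. The medium stays buffered, so the prenyl alkene, the alkyl silyl ether and the ester should survive.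

Step 15
Reactants: 24 methyl 2-hydroxy-6-[2-[(tert-butyldimethylsilyloxy)methyl]-6-hydroxy-4-methoxy-3-(3-methylbut-2-en-1-yl)phenoxy]benzoate; 25 prenyl bromide (1-bromo-3-methylbut-2-ene)
Product: 26 methyl 2-(3-methylbut-2-en-1-yloxy)-6-[2-[(tert-butyldimethylsilyloxy)methyl]-4-methoxy-3-(3-methylbut-2-en-1-yl)-6-(3-methylbut-2-en-1-yloxy)phenoxy]benzoate
Conditions: prenyl bromide (2.5 equiv), K2CO3 (3 equiv), DMF, rt → 40 °C
Reagents that add atoms: prenyl bromide (the second equivalent of 25, one molecule for each phenol), CC(C)=CCBr
Why: Double Williamson ether synthesis: each of the two phenoxides of 24 takes one molecule of prenyl bromide by SN2 at the primary allylic carbon, so two prenyl groups are installed in one operation. In a dipolar aprotic solvent O-alkylation dominates over C-alkylation, gentle warming brings the hydrogen-bonded salicylate hydroxyl to completion, and the silyl ether keeps the benzylic oxygen out of play.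

Step 16
Reactants: 26 methyl 2-(3-methylbut-2-en-1-yloxy)-6-[2-[(tert-butyldimethylsilyloxy)methyl]-4-methoxy-3-(3-methylbut-2-en-1-yl)-6-(3-methylbut-2-en-1-yloxy)phenoxy]benzoate
Product: 27 methyl 2-[2-(hydroxymethyl)-4-methoxy-3-(3-methylbut-2-en-1-yl)-6-(3-methylbut-2-en-1-yloxy)phenoxy]-6-(3-methylbut-2-en-1-yloxy)benzoate (target)
Conditions: TBAF, AcOH, THF, 0 °C → rt
Reagents that add atoms: none
Why: Fluoride-induced desilylation; the acetic acid buffer keeps the liberated alkoxide protonated so that it cannot attack the neighbouring hindered ester, and the prenyl ethers and alkenes are inert.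

## Compound list

1 | 2,3-dihydroxybenzaldehyde | O=Cc1cccc(O)c1O | starting material
2 | 5-bromo-2,3-dihydroxybenzaldehyde | O=Cc1cc(Br)cc(O)c1O | intermediate
3 | 5-bromo-2-hydroxy-3-(methoxymethoxy)benzaldehyde | O=Cc1cc(Br)cc(OCOC)c1O | intermediate
4 | 2-hydroxy-5-methoxy-3-(methoxymethoxy)benzaldehyde | O=Cc1cc(OC)cc(OCOC)c1O | intermediate
5 | 6-bromo-2-hydroxy-5-methoxy-3-(methoxymethoxy)benzaldehyde | O=Cc1c(Br)c(OC)cc(OCOC)c1O | intermediate
6 | 2-hydroxy-5-methoxy-3-(methoxymethoxy)-6-(3-methylbut-2-en-1-yl)benzaldehyde | O=Cc1c(CC=C(C)C)c(OC)cc(OCOC)c1O | intermediate
7 | 2-(hydroxymethyl)-4-methoxy-6-(methoxymethoxy)-3-(3-methylbut-2-en-1-yl)phenol | OCc1c(CC=C(C)C)c(OC)cc(OCOC)c1O | intermediate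
8 | bis(tert-butyldimethylsilyl) ether of 7 (silicon on the phenolic and on the benzylic oxygen) | CC(C)(C)[Si](C)(C)OCc1c(CC=C(C)C)c(OC)cc(OCOC)c1O[Si](C)(C)C(C)(C)C | intermediate (not isolated)
9 | 2-[(tert-butyldimethylsilyloxy)methyl]-4-methoxy-6-(methoxymethoxy)-3-(3-methylbut-2-en-1-yl)phenol | Oc1c(OCOC)cc(OC)c(CC=C(C)C)c1CO[Si](C)(C)C(C)(C)C | intermediate
10 | resorcinol | Oc1cccc(O)c1 | starting material
11 | 3-(methoxymethoxy)phenol | COCOc1cccc(O)c1 | intermediate
12 | 3-(methoxymethoxy)phenyl N-isopropylcarbamate | COCOc1cccc(OC(=O)NC(C)C)c1 | intermediate
13 | 3-(methoxymethoxy)phenyl N-(tert-butyldimethylsilyl)-N-isopropylcarbamate | COCOc1cccc(OC(=O)N(C(C)C)[Si](C)(C)C(C)(C)C)c1 | intermediate (not isolated)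
14 | 3-(methoxymethoxy)-2-(trimethylsilyl)phenyl N-(tert-butyldimethylsilyl)-N-isopropylcarbamate | COCOc1cccc(OC(=O)N(C(C)C)[Si](C)(C)C(C)(C)C)c1[Si](C)(C)C | intermediate (not isolated)
15 | 3-(methoxymethoxy)-2-(trimethylsilyl)phenyl N-isopropylcarbamate | COCOc1cccc(OC(=O)NC(C)C)c1[Si](C)(C)C | intermediate
16 | 3-(methoxymethoxy)-2-(trimethylsilyl)phenol | COCOc1cccc(O)c1[Si](C)(C)C | intermediate (not isolated)
17 | 3-(methoxymethoxy)-2-(trimethylsilyl)phenyl trifluoromethanesulfonate | COCOc1cccc(OS(=O)(=O)C(F)(F)F)c1[Si](C)(C)C | intermediate
18 | carbon dioxide | O=C=O | starting material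
19 | potassium phenoxide of 9 | [K+].[O-]c1c(OCOC)cc(OC)c(CC=C(C)C)c1CO[Si](C)(C)C(C)(C)C | intermediate (not isolated)
20 | 3-(methoxymethoxy)benzyne | COCOC1=CC=CC#C1 | intermediate (not isolated)
21 | 2-(methoxymethoxy)-6-[2-[(tert-butyldimethylsilyloxy)methyl]-4-methoxy-6-(methoxymethoxy)-3-(3-methylbut-2-en-1-yl)phenoxy]benzoic acid | OC(=O)c1c(OCOC)cccc1Oc1c(OCOC)cc(OC)c(CC=C(C)C)c1CO[Si](C)(C)C(C)(C)C | intermediate
22 | methyl ester of 21 | COC(=O)c1c(OCOC)cccc1Oc1c(OCOC)cc(OC)c(CC=C(C)C)c1CO[Si](C)(C)C(C)(C)C | intermediate
23 | bis(trimethylsilyl) aryl ether corresponding to 24 | COC(=O)c1c(O[Si](C)(C)C)cccc1Oc1c(O[Si](C)(C)C)cc(OC)c(CC=C(C)C)c1CO[Si](C)(C)C(C)(C)C | intermediate (not isolated)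
24 | methyl 2-hydroxy-6-[2-[(tert-butyldimethylsilyloxy)methyl]-6-hydroxy-4-methoxy-3-(3-methylbut-2-en-1-yl)phenoxy]benzoate | COC(=O)c1c(O)cccc1Oc1c(O)cc(OC)c(CC=C(C)C)c1CO[Si](C)(C)C(C)(C)C | intermediate
25 | prenyl bromide (1-bromo-3-methylbut-2-ene) | CC(C)=CCBr | starting material
26 | methyl 2-(3-methylbut-2-en-1-yloxy)-6-[2-[(tert-butyldimethylsilyloxy)methyl]-4-methoxy-3-(3-methylbut-2-en-1-yl)-6-(3-methylbut-2-en-1-yloxy)phenoxy]benzoate | COC(=O)c1c(OCC=C(C)C)cccc1Oc1c(OCC=C(C)C)cc(OC)c(CC=C(C)C)c1CO[Si](C)(C)C(C)(C)C | intermediate
27 | methyl 2-[2-(hydroxymethyl)-4-methoxy-3-(3-methylbut-2-en-1-yl)-6-(3-methylbut-2-en-1-yloxy)phenoxy]-6-(3-methylbut-2-en-1-yloxy)benzoate | COC(=O)c1c(OCC=C(C)C)cccc1Oc1c(OCC=C(C)C)cc(OC)c(CC=C(C)C)c1CO | target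

## Step count and least certain steps

Total: 16 steps (7 to phenol 9, 4 to silyl triflate 17, the coupling, 4 after it). Longest linear sequence: 12 steps (steps 1–7 and 12–16).

Step 12 (key step). The most likely failure is proton capture by the aryl anion before it meets CO2, which would give the ether without its carboxyl group. Reversible carbonate formation between the phenoxide and CO2 could also slow the addition, and the di-ortho substitution of the phenoxide aggravates both. Support for phenoxides in this three-component coupling is thinner than for amines. Fallback: a copper-catalysed Ullmann-type ether synthesis. It sets out from 9, which is coupled with methyl 2-bromo-6-(methoxymethoxy)benzoate F1 (from commercial methyl 2-bromo-6-hydroxybenzoate, MOMCl and i-Pr2NEt) using CuI, picolinic acid and K3PO4 in DMSO at 90 °C. The ortho ester assists the copper step, and the product is 22 directly, so the route is rejoined at 22 and acid 21 is bypassed.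

Step 3. Substitution may be sluggish on a ring that carries a phenoxide para to the bromide, and hydrodebromination or degradation of the aldehyde in hot methoxide may compete. Fallback: the oxygen is introduced through boron. Setting out from 3, Miyaura borylation (B2pin2, Pd(dppf)Cl2, KOAc, dioxane, 80 °C) gives 2-hydroxy-3-(methoxymethoxy)-5-(4,4,5,5-tetramethyl-1,3,2-dioxaborolan-2-yl)benzaldehyde F2. Oxidation of the C–B bond with trimethylamine N-oxide, which leaves the aldehyde alone where alkaline peroxide would cause Dakin oxidation, gives 2,5-dihydroxy-3-(methoxymethoxy)benzaldehyde F3. Methylation of the non-chelated C5 hydroxyl (MeI, 1 equiv, K2CO3, DMF) returns to 4.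

Step 5. Allylic transposition during transmetalation or reductive elimination could deliver the 1,1-dimethylallyl isomer, and oxidative addition at a bromide with two ortho substituents may be slow enough for protodebromination to compete. Fallback: from 5, Stille coupling with allyltributylstannane (Pd(PPh3)4, DMF, 90 °C), which has no regiochemical ambiguity, gives 6-allyl-2-hydroxy-5-methoxy-3-(methoxymethoxy)benzaldehyde F4. Cross-metathesis with 2-methylbut-2-ene (second-generation Grubbs catalyst, CH2Cl2, 40 °C) turns the allyl into a prenyl group and returns to 6.

Step 14. Cleavage of the ring A acetal, which is crowded by the ester, may be incomplete, and insufficient buffering could lead to loss of the silyl ether or attack on the prenyl alkene. Loss of the silyl ether alone would be harmless, since the alcohol is wanted in the end. Fallback: from 22, Brønsted acid solvolysis (HCl generated from AcCl in MeOH, 0 °C → rt, short contact) removes both acetals and the silyl ether in one operation to give methyl 2-hydroxy-6-[2-hydroxy-6-(hydroxymethyl)-4-methoxy-3-(3-methylbut-2-en-1-yl)phenoxy]benzoate F5. No phenol stands ortho to the C-prenyl group, so chroman formation is not possible. Alkylation of the two phenols with two equivalents of 25 and K2CO3 in DMF, which leaves the primary alcohol untouched, then rejoins the route at 27.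

Step 2. The electrophile may be taken partly by the chelated C2 oxygen or by both oxygens. Fallback: from 2, both hydroxyls are protected (MOMCl, i-Pr2NEt, CH2Cl2) to give 5-bromo-2,3-bis(methoxymethoxy)benzaldehyde F6. The acetal ortho to the formyl group is then removed selectively by chelation-assisted cleavage with MgBr2·OEt2 (Et2O–CH2Cl2, rt), returning to 3.

## Further compounds

F1 | step 12 | methyl 2-bromo-6-(methoxymethoxy)benzoate | COC(=O)c1c(Br)cccc1OCOC
F2 | step 3 | 2-hydroxy-3-(methoxymethoxy)-5-(4,4,5,5-tetramethyl-1,3,2-dioxaborolan-2-yl)benzaldehyde | O=Cc1cc(B2OC(C)(C)C(C)(C)O2)cc(OCOC)c1O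
F3 | step 3 | 2,5-dihydroxy-3-(methoxymethoxy)benzaldehyde | O=Cc1cc(O)cc(OCOC)c1O
F4 | step 5 | 6-allyl-2-hydroxy-5-methoxy-3-(methoxymethoxy)benzaldehyde | O=Cc1c(CC=C)c(OC)cc(OCOC)c1O
F5 | step 14 | methyl 2-hydroxy-6-[2-hydroxy-6-(hydroxymethyl)-4-methoxy-3-(3-methylbut-2-en-1-yl)phenoxy]benzoate | COC(=O)c1c(O)cccc1Oc1c(O)cc(OC)c(CC=C(C)C)c1CO
F6 | step 2 | 5-bromo-2,3-bis(methoxymethoxy)benzaldehyde | O=Cc1cc(Br)cc(OCOC)c1OCOC
A1 | alternative 1 | eight-membered dibenzodioxocinone lactone with 4'-hydroxy, 2'-tert-butoxy and 5'-prenyl groups on ring B and a 2-(methoxymethoxy) group on ring A | O=C1OCc2c(CC=C(C)C)c(O)cc(OC(C)(C)C)c2Oc2cccc(OCOC)c12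
A2 | alternative 1 | pentacarbonyl{(1-tert-butoxyethenyl)[3-(methoxymethoxy)-2-{[(6-methylhept-5-en-2-yn-1-yl)oxy]carbonyl}phenoxy]methylidene}chromium | O=C=[Cr](=C=O)(=C=O)(=C=O)(=C=O)=C(Oc1cccc(OCOC)c1C(=O)OCC#CCC=C(C)C)C(=C)OC(C)(C)C
A3 | alternative 2 | methyl 2-[6-(dimethoxymethyl)-2-hydroxy-4-methoxy-5-(3-methylbut-2-en-1-yl)phenoxy]-6-(3-methylbut-2-en-1-yloxy)benzoate | COC(=O)c1c(OCC=C(C)C)cccc1Oc1c(O)cc(OC)c(CC=C(C)C)c1C(OC)OC
A4 | alternative 2 | methyl 2-{[(3E)-4,7,7-trimethoxy-5-(3-methylbut-2-en-1-yl)-2,6-dioxohept-3-en-1-yl]oxy}-6-(3-methylbut-2-en-1-yloxy)benzoate, racemic at the prenyl-bearing carbon | COC(=O)c1c(OCC=C(C)C)cccc1OCC(=O)/C=C(/OC)C(CC=C(C)C)C(=O)C(OC)OC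
A5 | alternative 3 | methyl 2-hydroxy-6-[2-[(tert-butyldimethylsilyloxy)methyl]-4-methoxy-3-(3-methylbut-2-en-1-yl)-6-(3-methylbut-2-en-1-yloxy)phenoxy]benzoate | COC(=O)c1c(O)cccc1Oc1c(OCC=C(C)C)cc(OC)c(CC=C(C)C)c1CO[Si](C)(C)C(C)(C)C
A6 | alternative 3 | methyl 3-[2-[(tert-butyldimethylsilyloxy)methyl]-4-methoxy-3-(3-methylbut-2-en-1-yl)-6-(3-methylbut-2-en-1-yloxy)phenoxy]prop-2-ynoate | COC(=O)C#COc1c(OCC=C(C)C)cc(OC)c(CC=C(C)C)c1CO[Si](C)(C)C(C)(C)C
A7 | alternative 3 | 1-methoxy-1-(trimethylsilyloxy)buta-1,3-diene, mixture of geometric isomers | C=CC=C(OC)O[Si](C)(C)C
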